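## Structural features

The atom labels used throughout are: ring A = C1 (benzoyl), C2 (C=O), C3, C4 (C=O), C5 (geranyl), C9 (C=O); ring B = C5, C6, C7, C8 (CMe2), C1, C9; C10–C11 ties C7 to C3; the cyclopentane is C3, C11, C12 (CMe2), C13, C14; C15 is the isopropenyl carbon on C13. Rings A and B form a bicyclo[3.3.1]nonane-2,4,9-trione whose two inward carbons C3 and C7 are joined by the C10–C11 bridge, so the core is a homoadamantane; the cyclopentane is fused on the C3–C11 edge and leans towards C4. Of the six stereocentres, C1, C3, C5 and C7 are locked together by the cage, whereas C11 (next to C3) and C13 (separated from C11 by the quaternary C12) have to be chosen; H–C11 and the isopropenyl group are cis on the five-membered ring. Five carbons are fully substituted (C1, C3, C5, C8, C12), and C1 and C8 are neighbours. The fragile parts are the non-enolisable β-tricarbonyl array (open to retro-Claisen cleavage by nucleophiles) and three acid-sensitive olefins (two in the geranyl chain, one isopropenyl). The real difficulty is to build the cage with its quaternary carbons and to fix C11 in absolute terms. The feature that the key step uses is that ring A with its three oxygens, the C1 benzoyl and the C5 geranyl group is a masked 2,4,6-trihydroxybenzophenone whose meta carbons C3 and C5 are spanned by the chain C11–C10–C7–C6, i.e. by the seven-membered ring C3, C4, C5, C6, C7, C10, C11.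

## Logic of the disconnections

**15 to 14.** The bond C12–C13 is cut together with the isopropenyl double bond, the retron of a cation–olefin cyclisation ended by loss of a methyl proton. This removes the cyclopentane and C13 and leaves 14, a cage with a prenyl group on C3 and a silyl ether on C12. The forward step must make the C12 cation without free protons, attack through C13, and place C15 on the face syn to H–C11. It is put last because only then is no enol oxygen left that could trap the C15 cation.

**14 to 13.** The bond C1–C8 between two quaternary carbons is cut; a tertiary cation captured by an enol carbon is the most direct way to such a bond. The cage opens to the bicyclo[4.3.1] system 13, C1 becomes an enol carbon again, and C7 and C1 cease to be stereocentres. The forward step must ionise the C7 carbinol while the C12 silyl ether stays, move the charge to C8, and bond through carbon rather than oxygen.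

**13 to 11 and 12.** The bond C3–C14 is cut. In 11 the hydrogen on C3 is the only one left next to a carbonyl group, so the quaternary centre can be made by enolate alkylation with 12. The demand is formation and C-alkylation of a bridgehead enolate; the bridge leaves only one face open.

**11 to 9 and 10.** The bond C7–C8 is cut, which returns the C7 ketone of 9 and the three-carbon nucleophile 10. The forward addition must pick the C7 ketone among four carbonyl groups. Doing this before step 6 also removes the only ketone whose enolate could undo the C3–C11 bond by β-elimination.

**9 to 3 and 7 (through 8).** The bonds C5–C6 and C3–C11 are cut. This takes the seven-membered ring away, re-aromatises ring A and removes three stereocentres at once, leaving an aromatic ring and a five-carbon chain. The forward operation needs conjugate addition before substitution, carbon before oxygen, C5 before C1, and one configuration at C11. The chain component is improved in one respect: the C12 oxygen is carried as a triethylsilyl ether in 7. A free tertiary hydroxyl could displace the chloride (six-membered ether), form lactols with the C7 and C4 carbonyls, and ionise too early in step 7; the silyl ether does none of this and serves as the leaving group in step 8.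

**7 to 6, and 6 to 4 and 5.** The O–Si bond is cut, then the C10=C11 double bond by cross-metathesis. The hindered alcohol is silylated after the metathesis because the free carbinol is the better metathesis partner.

**3 to 1 and 2.** The bond between C5 and the geranyl chain is cut; mono-C-alkylation of the symmetrical phenol 1 by 2 is the forward demand.

## Other disconnections considered

**Alternative 1:** Ring A is cut at both acyl bonds, C4–C5 and C1–C2, so that it closes last. The precursor A2 is a 3,3-dimethylcyclohexanone enol silane (ring B, C9=C5) whose C7 carries, through C10, the finished cyclopentane with a 2,2-disubstituted malonyl dichloride at C3. The forward step is a double C-acylation of the Effenberger type: C5 attacks one acid chloride (seven-membered ring), then the enol towards C1 attacks the other, giving the cage A1.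
- In its favour: the reaction type is an established entry to bicyclo[3.3.1]nonane triones, and a fully substituted malonyl chloride cannot form a ketene. C3 is quaternary from the start, so neither a dearomatisation with its carbon/oxygen ambiguity nor a bridgehead alkylation at C3 is needed; on these two points it is better than the chosen plan. C7, C11 and C13 are set on ordinary rings.
- Against it: A1 has hydrogen on C1 and C5, so benzoyl and geranyl must be put on two bridgeheads of a rigid, non-enolisable cage, one of them next to the quaternary C8. The first acylation must close a seven-membered ring against O-acylation and oligomerisation. A2 has three stereocentres on two rings joined by one methylene and needs a long enantioselective synthesis.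
- Comparison: at the ring-forming stage it is mechanistically equal or better, but the two late bridgehead substitutions are weaker than the early aromatic placement of benzoyl and geranyl, and the step count would be far higher.

**Alternative 2:** Only the cage bond C3–C11 is cut. The precursor A4 is a bicyclo[3.3.1]nonane trione (benzoyl on C1, geranyl on C5, prenyl on the enolised C3) whose C7 arm ends in an (E)-allylic methyl carbonate. Pd(PPh3)4 ionises the carbonate and the C3 enolate attacks the inner allyl terminus C11, which closes the seven-membered ring and leaves an isopropenyl group on C11 (A3).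
- In its favour: a stabilised 1,3-dicarbonyl enolate and an allyl complex of divalent palladium are a well-matched pair, O-allylation is reversible, the medium is neutral, and C3 becomes quaternary in the ring-forming step. In carbon-versus-oxygen selectivity it is better than the chosen key step.
- Against it: attack must occur at the more substituted allyl terminus (the other end would give a nine-membered ring), the C7 arm must be axial on ring B, and C11 arises under substrate control without an obvious bias. After A3 the cyclopentane still has to be closed, so the end game is no shorter (equal). A4, with two different side chains on C5 and C7 and four stereocentres, is itself a long target.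
- Comparison: the chosen plan reaches the same oxidation pattern in one step from an aromatic ring and sets C11 by catalyst control before the cage exists.

**Alternative 3:** Ring A is cut at C5–C9 and C2–C3, which removes C9, C1 and C2 as a malonyl unit. The precursor A6 is the enol silane of a hydroazulenone (seven-membered C4 ketone with a C7 isopropylidene, fused to the finished cyclopentane). Malonyl dichloride acylates C5 and then the ring-fusion carbon C3, giving A5.
- In its favour: the carbocycle with C11 and C13 can be made by terpene-type chemistry; C1 is then a doubly activated methylene, so benzoylation is a simple C-acylation (better than any bridgehead acylation); ring B would close by the same cationic C8–C1 bond formation used here (equal).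
- Against it: the second acylation must occur at the more hindered ring-fusion carbon and on the same face as the first; this annulation is established for six-membered ketones but hardly for seven-membered ones; geranyl must still go on the bridgehead C5 (the same kind of step as step 6 here, equal); A6 needs its own enantioselective synthesis.
- Comparison: in step economy the chosen plan is clearly ahead, because the aromatic starting material already carries the benzoyl, the geranyl and all three ring oxygens. In certainty of the ring-forming event the two are comparable, each resting on one unproven bridging step.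

Key step: step 4

Remarks on the chemistry (assumptions):
- 5 is taken as a purchasable, stabilised reagent and is used at once; it polymerises on standing.
- The sense of induction in step 4 depends on whether the catalyst is the quinine- or the quinidine-derived pseudoenantiomer; one calibration run settles the choice.
- 9, 11 and 13 are written as the tautomer with hydrogen (or prenyl) on C3 and the enol between C1 and C9. The C7 carbinol centre of 11 and 13 forms as a mixture and disappears in step 7.

Step 1
Reactants: 1 2,4,6-trihydroxybenzophenone; 2 geranyl bromide
Product: 3 3-geranyl-2,4,6-trihydroxybenzophenone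
Conditions: DBU (1.0 equiv), THF, 0 → 23 °C; 2 (0.9 equiv) added last
Reagents that add atoms: none
Why: C-allylation of a phloroglucinol mono-phenoxide by an allylic bromide (Friedel–Crafts-type alkylation); the ring carbon between two oxygens is the softest site, and a small deficit of 2 limits the digeranyl and O-alkyl by-products. No stereocentre is formed.

Step 2
Reactants: 4 2-methylbut-3-en-2-ol; 5 1-chlorobut-3-en-2-one
Product: 6 (E)-1-chloro-5-hydroxy-5-methylhex-3-en-2-one
Conditions: second-generation Grubbs catalyst (3 mol %), 4 (3 equiv), CH2Cl2, 40 °C
Reagents that add atoms: none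
Why: Olefin cross-metathesis between an electron-poor vinyl ketone and a hindered tertiary allylic alcohol, neither of which dimerises readily; the thermodynamically preferred E-olefin is expected and excess 4 is volatile.

Step 3
Reactants: 6 (E)-1-chloro-5-hydroxy-5-methylhex-3-en-2-one
Product: 7 (E)-1-chloro-5-methyl-5-(triethylsilyloxy)hex-3-en-2-one
Conditions: Et3SiOTf (1.1 equiv), 2,6-lutidine (1.5 equiv), CH2Cl2, −78 °C
Reagents that add atoms: triethylsilyl trifluoromethanesulfonate, CC[Si](CC)(CC)OS(=O)(=O)C(F)(F)F
Why: Silylation of a tertiary alcohol with a silyl triflate; the hindered pyridine base cannot alkylate at the chloromethyl ketone, and the low temperature keeps the ketone from forming a silyl enol ether.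

Step 4
Reactants: 3 3-geranyl-2,4,6-trihydroxybenzophenone; 7 (E)-1-chloro-5-methyl-5-(triethylsilyloxy)hex-3-en-2-one
Product: 9 bridged enol-trione (bicyclo[4.3.1]decane; C3–H tautomer; C7 ketone; C12 triethylsilyl ether; 3S,5S,11R), via Michael adduct 8 (not isolated)
Conditions: N-[3,5-bis(trifluoromethyl)phenyl]-N'-(6'-methoxycinchonan-9-yl)thiourea (10 mol %, 9-epi-quinine or 9-epi-quinidine series, the one appropriate for (R)-8), toluene–CH2Cl2, 0 °C; then LiOH·H2O (2.2 equiv), THF–H2O (4:1), 0 → 23 °C; pH 4 buffer as soon as 8 is consumed
Reagents that add atoms: none
Why: Proposed new method: the thiourea binds the enone carbonyl of 7 while the quinuclidine nitrogen, held as an ammonium phenoxide pair by the acidic phenol 3, delivers the only unsubstituted ring carbon C3 to C11 with re-aromatisation (closest known type: organocatalytic Friedel–Crafts conjugate additions of phloroglucinols and naphthols to electron-poor olefins), so the catalyst sets C11 (R in 8). LiOH then forms the di-phenoxide and C5 displaces chloride from C6 in a 7-exo-tet alkylative dearomatisation (closest known type: base-mediated C-alkylation of acylphloroglucinols at an already substituted ring carbon to give cyclohexadienones). A four-carbon chain is too short to reach from an in-plane substituent on C3 to the face of C5, so closure is expected to run through the C3-protonated keto tautomer of the phenoxide, in which C11 is axial; this is also why 9 is the C3–H tautomer (an enol towards C4 is excluded at the bridgehead and one towards C2 is strained). Allylic 1,3-strain in 8 keeps H–C11 in the ring plane next to the C2 oxygen, so C10 and the silyloxypropyl arm lie on opposite faces on the C4 side; C10 reaches C5 on its own face, which fixes C5 and C3 relative to C11. C5 is preferred over the equally distant C1 because the acyl-bearing carbon is the least nucleophilic ring position, and carbon over oxygen because the phenoxide oxygens are hydrogen-bonded in the aqueous medium and tied to lithium. Conjugate addition precedes substitution because the first stage is run without base, where the chloromethyl ketone is inert to the neutral phenol; the silyl ether removes the 6-exo-tet attack of a C12 alkoxide on C6, and the limited amount of base restrains hydroxide attack on the chloroketone and retro-Michael opening of 9.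

Step 5
Reactants: 9 bridged enol-trione; 10 isopropylmagnesium chloride
Product: 11 C7 isopropyl carbinol of 9 (3S,5S,11R; C7 epimers)
Conditions: CeCl3 (anhydrous, 4 equiv), 10 (3.5 equiv), THF, −78 → −20 °C; NH4Cl (aq)
Reagents that add atoms: none
Why: Organocerium 1,2-addition to a ketone: the first equivalent deprotonates the enol, whose metal triketonate is inert, and the C7 ketone between two methylene groups is attacked in preference to the C4 ketone between the two bridgeheads. The low basicity of the cerium reagent avoids enolisation and β-elimination of the C3–C11 bond; the new C7 centre is of no consequence.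

Step 6
Reactants: 11 C7 isopropyl carbinol; 12 prenyl bromide
Product: 13 C3-prenylated carbinol (3S,5S,11R; C7 epimers)
Conditions: LiN(SiMe3)2 (3.3 equiv), THF, −78 → 0 °C; then 12 (1.2 equiv), −78 → 0 °C
Reagents that add atoms: none
Why: Alkylation of a bridgehead 1,3-dicarbonyl enolate: after the two hydroxyl protons, H–C3 is the only proton next to a carbonyl group in 11, and its enolate towards C2 is allowed by the Bredt rule because the double bond lies trans in the nine-membered ring C1–C2–C3–C11–C10–C7–C6–C5–C9. Carbon is alkylated because an O-allyl product would be a bridgehead enol ether, and only the outer face of C3 is open, so its configuration is fixed by the bridge.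

Step 7
Reactants: 13 C3-prenylated carbinol
Product: 14 homoadamantane trione with prenyl on C3 and the silyloxypropyl group on C11 (1S,3S,5R,7R,11R)
Conditions: BF3·OEt2 (0.3 equiv), 4 Å molecular sieves, CH2Cl2, −78 → −20 °C; NaHCO3 (aq)
Reagents that add atoms: none
Why: Cationic alkylation of an enolised triketone (the biomimetic way to the C1–C8 bond): the free tertiary carbinol ionises much faster than the silyl ether, a 1,2-hydride shift moves the charge from C7 to C8, and the enol carbon C1, whose π-face points at the bridge, closes the chair-like six-membered ring B. C7 and C1 are set by the cage, since only the invertomer with C8 pointing at C1 can close while the other reverts by hydride shift; a tertiary enol ether formed by attack through oxygen can re-ionise.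

Step 8
Reactants: 14 homoadamantane trione silyl ether
Product: 15 target (1S,3S,5R,7R,11S,13S)
Conditions: Me3SiOTf (1.5 equiv), 2,6-di-tert-butyl-4-methylpyridine (2.5 equiv), CH2Cl2, −78 → −20 °C
Reagents that add atoms: none
Why: Cation–olefin cyclisation to a five-membered ring: silyl transfer to the ether oxygen expels a disiloxane, C13 of the prenyl group attacks C12 (Markovnikov), and with C1 now quaternary no enol oxygen can trap the C15 cation, which loses a methyl proton to the buffered medium; the tetrasubstituted olefin is disfavoured by strain against the C12 methyl groups. C13 is set by the transition state that puts C15 on the face of the new ring syn to H–C11, away from C10 and the C4 carbonyl.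

## Compound list

1 | (2,4,6-trihydroxyphenyl)(phenyl)methanone (2,4,6-trihydroxybenzophenone) | O=C(c1ccccc1)c1c(O)cc(O)cc1O | starting material
2 | (2E)-1-bromo-3,7-dimethylocta-2,6-diene (geranyl bromide) | CC(C)=CCC/C(C)=C/CBr | starting material
3 | {3-[(2E)-3,7-dimethylocta-2,6-dien-1-yl]-2,4,6-trihydroxyphenyl}(phenyl)methanone | O=C(c1ccccc1)c1c(O)cc(O)c(C/C=C(\C)CCC=C(C)C)c1O | intermediate
4 | 2-methylbut-3-en-2-ol | C=CC(C)(C)O | starting material
5 | 1-chlorobut-3-en-2-one | C=CC(=O)CCl | starting material
6 | (3E)-1-chloro-5-hydroxy-5-methylhex-3-en-2-one | CC(C)(O)/C=C/C(=O)CCl | intermediate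
7 | (3E)-1-chloro-5-methyl-5-[(triethylsilyl)oxy]hex-3-en-2-one | CC[Si](CC)(CC)OC(C)(C)/C=C/C(=O)CCl | intermediate
8 | (4R)-4-{3-benzoyl-5-[(2E)-3,7-dimethylocta-2,6-dien-1-yl]-2,4,6-trihydroxyphenyl}-1-chloro-5-methyl-5-[(triethylsilyl)oxy]hexan-2-one (Michael adduct, C11 is R) | CC[Si](CC)(CC)OC(C)(C)[C@H](CC(=O)CCl)c1c(O)c(C(=O)c2ccccc2)c(O)c(C/C=C(\C)CCC=C(C)C)c1O | intermediate
9 | (1S,5R,6S)-8-benzoyl-1-[(2E)-3,7-dimethylocta-2,6-dien-1-yl]-9-hydroxy-5-{2-[(triethylsilyl)oxy]propan-2-yl}bicyclo[4.3.1]dec-8-ene-3,7,10-trione (in the text labels 3S,5S,11R; hydrogen on C3, ketone at C7) | CC[Si](CC)(CC)OC(C)(C)[C@@H]1CC(=O)C[C@]2(C/C=C(\C)CCC=C(C)C)C(=O)[C@H]1C(=O)C(C(=O)c1ccccc1)=C2O | intermediate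
10 | isopropylmagnesium chloride [chloro(propan-2-yl)magnesium] | CC(C)[Mg]Cl | starting material
11 | 9 with the C7 ketone turned into C(OH)(CHMe2): 8-benzoyl-1-geranyl-3,9-dihydroxy-3-(propan-2-yl)-5-{2-[(triethylsilyl)oxy]propan-2-yl}bicyclo[4.3.1]dec-8-ene-7,10-dione (text labels 3S,5S,11R; C7 epimers) | CC[Si](CC)(CC)OC(C)(C)[C@@H]1CC(O)(C(C)C)C[C@]2(C/C=C(\C)CCC=C(C)C)C(=O)[C@H]1C(=O)C(C(=O)c1ccccc1)=C2O | intermediate
12 | 1-bromo-3-methylbut-2-ene (prenyl bromide) | CC(C)=CCBr | starting material
13 | 11 with a 3-methylbut-2-en-1-yl group on C3 in place of hydrogen, on the outer face (text labels 3S,5S,11R; C7 epimers) | CC[Si](CC)(CC)OC(C)(C)[C@@H]1CC(O)(C(C)C)C[C@]2(C/C=C(\C)CCC=C(C)C)C(=O)[C@@]1(CC=C(C)C)C(=O)C(C(=O)c1ccccc1)=C2O | intermediate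
14 | homoadamantane-2,4,9-trione (tricyclo[4.3.1.1(3,8)]undecane core) with benzoyl on C1, prenyl on C3, geranyl on C5, two methyls on C8 and 2-[(triethylsilyl)oxy]propan-2-yl on C11 (text labels 1S,3S,5R,7R,11R) | CC(C)=CC[C@@]12C(=O)[C@@]3(C/C=C(\C)CCC=C(C)C)C[C@@H](C[C@H]1C(C)(C)O[Si](CC)(CC)CC)C(C)(C)[C@](C(=O)c4ccccc4)(C3=O)C2=O | intermediate
15 | target: homoadamantane-2,4,9-trione with benzoyl on C1, geranyl on C5, two methyls on C8 and a cyclopentane C3–C11–C12(Me2)–C13(isopropenyl)–C14 fused on C3–C11 (text labels 1S,3S,5R,7R,11S,13S) | C=C(C)[C@@H]1C[C@@]23C(=O)[C@@]4(C/C=C(\C)CCC=C(C)C)C[C@@H](C[C@H]2C1(C)C)C(C)(C)[C@](C(=O)c1ccccc1)(C4=O)C3=O | target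

## Step count and least certain steps

Total: 8 steps. Longest linear sequence: 7 steps (steps 2 to 8, from 4 and 5).

**Step 4 (key step, the proposed new method).**
- What may go wrong: the conjugate addition at the neopentyl-type carbon C11 may be slow, so that a background reaction erodes the enantioselectivity. In the base stage, closure through a phenoxide oxygen (aryl ether), or hydroxide attack or Favorskii-type rearrangement of the chloromethyl ketone, may outrun closure at C5, which needs the less populated C3–H tautomer. Base may also reopen 9 by β-elimination of the C3–C11 bond from the C10 enolate.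
- Fallback (known reactions only): it sets out from 3 and 7 and returns at 9. The addition stage is worked up and 8 is isolated. Luche reduction (NaBH4, CeCl3·7H2O, MeOH, −78 °C) of the chloromethyl ketone gives the chlorohydrin F1 as C7 epimers. KOt-Bu in t-BuOH–THF converts it into the terminal epoxide F2, which the phenoxide opens at C6 by intramolecular C-alkylation in a protic medium to give the bridged C7 alcohol F3. Dess–Martin periodinane (NaHCO3, CH2Cl2) restores the ketone and gives 9. The ketone-derived side reactions are absent in this sequence.

**Step 7.**
- What may go wrong: early loss of the silyl ether and ionisation at C12 while C1 is still an enol (trapping of the C15 cation by enol oxygen); closure of C1 onto C7 before the hydride shift; capture of the cation by the nearby geranyl olefin; elimination to olefins that do not re-enter at low acidity.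
- Fallback: it sets out from 13 and returns at 15. Dehydration with the Burgess reagent (benzene, 50 °C) gives the C7 isopropylidene compound F4 (with endocyclic isomers that enter the same cation manifold). Neat formic acid at 23 °C protonates the olefin; attack through oxygen is reversible in this medium, attack through C1 is not. The silyl ether is lost, C12 ionises and the cyclopentane closes in the same flask, the C15 cation ending as the tertiary formate F5. KHCO3 in MeOH at 0 °C gives the tertiary alcohol F6, and Burgess dehydration (syn-elimination towards a methyl group) gives 15.

**Step 8.**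
- What may go wrong: poor regiocontrol in the proton loss from the C15 cation (tetrasubstituted olefin, or hydride shift from C13); capture of the cation by triflate; acid-induced attack on the geranyl olefins if the buffer is insufficient.
- Fallback: it sets out from 14 and returns at 15. HF·pyridine (THF, 0 → 23 °C) frees the tertiary carbinol F7, and Burgess dehydration gives the C11 isopropenyl compound F8 (the same structure as A3). Hydrogen-atom-transfer cycloisomerisation with chloro[N,N'-bis(3,5-di-tert-butylsalicylidene)cyclohexane-1,2-diaminato]cobalt (trivalent cobalt, 5 mol %) and PhSiH3 (5 mol %) in benzene adds a hydrogen atom to the 1,1-disubstituted olefin; the C12 radical closes 5-exo onto C13 and the C15 radical returns a methyl hydrogen to cobalt, giving 15 without a cationic intermediate.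

**Step 6.**
- What may go wrong: incomplete formation of the strained bridgehead enolate, or alkylation of the triketonate on oxygen or on C1.
- Fallback: it sets out from 11 and returns at 13. The trianion of 11 is alkylated with allyl bromide, a smaller and more reactive electrophile, to give the C3-allyl compound F9. Cross-metathesis with 2-methylbut-2-ene (second-generation Grubbs catalyst, CH2Cl2, 40 °C) turns allyl into prenyl and gives 13; the trisubstituted geranyl olefins react slowly in metathesis.

**Step 2.**
- What may go wrong: polymerisation of 5 and deactivation of the catalyst by the chloromethyl ketone, leading to low conversion.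
- Fallback: it sets out from 4 and returns at 7, so that 5, 6 and step 3 are not needed. Et3SiOTf and 2,6-lutidine give the silyl ether F10. Ozonolysis (O3, CH2Cl2, −78 °C; Me2S) gives the aldehyde F11. Wittig reaction with the stabilised ylide 1-chloro-3-(triphenyl-λ5-phosphanylidene)propan-2-one (toluene, 80 °C) gives 7 with E geometry.

## Further compounds

F1 | step 4 | (4R)-4-[3-benzoyl-5-geranyl-2,4,6-trihydroxyphenyl]-1-chloro-5-methyl-5-[(triethylsilyl)oxy]hexan-2-ol (C2 epimers) | CC[Si](CC)(CC)OC(C)(C)[C@H](CC(O)CCl)c1c(O)c(C(=O)c2ccccc2)c(O)c(C/C=C(\C)CCC=C(C)C)c1O
F2 | step 4 | terminal epoxide of F1: {3-geranyl-2,4,6-trihydroxy-5-[(2R)-3-methyl-1-(oxiran-2-yl)-3-[(triethylsilyl)oxy]butan-2-yl]phenyl}(phenyl)methanone | CC[Si](CC)(CC)OC(C)(C)[C@H](CC1CO1)c1c(O)c(C(=O)c2ccccc2)c(O)c(C/C=C(\C)CCC=C(C)C)c1O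
F3 | step 4 | 9 with a secondary hydroxyl on C7 in place of the ketone (C7 epimers) | CC[Si](CC)(CC)OC(C)(C)[C@@H]1CC(O)C[C@]2(C/C=C(\C)CCC=C(C)C)C(=O)[C@H]1C(=O)C(C(=O)c1ccccc1)=C2O
F4 | step 7 | 13 dehydrated to the C7 isopropylidene compound | CC[Si](CC)(CC)OC(C)(C)[C@@H]1CC(=C(C)C)C[C@]2(C/C=C(\C)CCC=C(C)C)C(=O)[C@@]1(CC=C(C)C)C(=O)C(C(=O)c1ccccc1)=C2O
F5 | step 7 | 15 with a 2-(formyloxy)propan-2-yl group on C13 in place of isopropenyl | O=COC(C)(C)[C@@H]1C[C@@]23C(=O)[C@@]4(C/C=C(\C)CCC=C(C)C)C[C@@H](C[C@H]2C1(C)C)C(C)(C)[C@](C(=O)c1ccccc1)(C4=O)C3=O
F6 | step 7 | 15 with a 2-hydroxypropan-2-yl group on C13 in place of isopropenyl | CC(C)(O)[C@@H]1C[C@@]23C(=O)[C@@]4(C/C=C(\C)CCC=C(C)C)C[C@@H](C[C@H]2C1(C)C)C(C)(C)[C@](C(=O)c1ccccc1)(C4=O)C3=O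
F7 | step 8 | 14 with a free 2-hydroxypropan-2-yl group on C11 | CC(C)=CC[C@@]12C(=O)[C@@]3(C/C=C(\C)CCC=C(C)C)C[C@@H](C[C@H]1C(C)(C)O)C(C)(C)[C@](C(=O)c4ccccc4)(C3=O)C2=O
F8 | step 8 | cage trione with prenyl on C3 and isopropenyl on C11 | CC(C)=CC[C@@]12C(=O)[C@@]3(C/C=C(\C)CCC=C(C)C)C[C@@H](C[C@H]1C(C)=C)C(C)(C)[C@](C(=O)c4ccccc4)(C3=O)C2=O
F9 | step 6 | 11 with a prop-2-en-1-yl group on C3 in place of hydrogen | CC[Si](CC)(CC)OC(C)(C)[C@@H]1CC(O)(C(C)C)C[C@]2(C/C=C(\C)CCC=C(C)C)C(=O)[C@@]1(CC=C)C(=O)C(C(=O)c1ccccc1)=C2O
F10 | step 2 | triethyl[(2-methylbut-3-en-2-yl)oxy]silane | C=CC(C)(C)O[Si](CC)(CC)CC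
F11 | step 2 | 2-methyl-2-[(triethylsilyl)oxy]propanal | CC[Si](CC)(CC)OC(C)(C)C=O
A1 | alternative 1 | cage trione with hydrogen on C1 and C5 | C=C(C)[C@@H]1C[C@@]23C(=O)[C@H]4C[C@@H](C[C@H]2C1(C)C)C(C)(C)[C@H](C4=O)C3=O
A2 | alternative 1 | ring B enol silane carrying the cyclopentane with a 2,2-disubstituted malonyl dichloride at C3 | C=C(C)[C@@H]1CC(C(=O)Cl)(C(=O)Cl)[C@@H](C[C@@H]2CC=C(O[Si](C)(C)C)CC2(C)C)C1(C)C
A3 | alternative 2 | cage trione with prenyl on C3 and isopropenyl on C11 | CC(C)=CC[C@@]12C(=O)[C@@]3(C/C=C(\C)CCC=C(C)C)C[C@@H](C[C@H]1C(C)=C)C(C)(C)[C@](C(=O)c4ccccc4)(C3=O)C2=O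
A4 | alternative 2 | bicyclo[3.3.1]nonane trione (enolised at C2–C3) with benzoyl on C1, prenyl on C3, geranyl on C5 and an (E)-4-(methoxycarbonyloxy)-3-methylbut-2-enyl arm on C7 | CC(C)=CCC1=C(O)[C@@]2(C(=O)c3ccccc3)C(=O)[C@](C/C=C(\C)CCC=C(C)C)(C[C@@H](C/C=C(\C)COC(=O)OC)C2(C)C)C1=O
A5 | alternative 3 | tricyclic trione with ring A closed across the seven-membered ring | C=C(C)[C@@H]1C[C@@]23C(=O)[C@@H](CC(=C(C)C)C[C@H]2C1(C)C)C(=O)CC3=O
A6 | alternative 3 | hydroazulenone enol silane with C7 isopropylidene | C=C(C)[C@@H]1CC2C(O[Si](C)(C)C)=CCC(=C(C)C)C[C@H]2C1(C)C
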